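**Plan**

The retrosynthesis first removes two MOM masks. It then cuts ring C (O-1–C-2 and C-3–OH, Algar–Flynn–Oyamada), the chalcone Cα=Cβ bond (Claisen–Schmidt), the pyran O–CMe2 and C-3''–C-4'' bonds of the ring B/D aldehyde, and the two aryl–prenyl bonds of ring A.
Enabling feature: O-3' and C-4' are ortho on ring B. Ring D (O–CMe2–CH=CH) is therefore the closed valence tautomer of the o-quinone methide O=C-3'–C-4'=CH–CH=CMe2, and joining O to CMe2 restores the aromatic sextet of ring B.
One flask calls up this o-quinone methide from 2-hydroxyterephthalaldehyde and an alkenylboronic acid, with a secondary amine as a catalytic helper that is expelled again. This forms one C–C bond, one C–O bond and ring D, fixes the 3'-O/4'-C orientation and leaves the formyl handle free.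
Forward order: ring A is bought, diprenylated and masked. Ring D is closed on the bought ring B, the two halves are joined as a chalcone, ring C is closed last, and the MOM groups are removed.
Stereochemistry: the target has no stereocentre and its ring D alkene is cis by ring constraint. All transient stereocentres are racemic and are erased within the step that forms them.

Key step: step 3

Remark: 2-hydroxyterephthalaldehyde and (2-methylprop-1-en-1-yl)boronic acid are taken to be catalogue compounds. The route is planned for the isomer with the pyran oxygen at C-3' and the pyran vinyl carbon at C-4'.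

**Step 1**
Reactants: 1 2,4,6-trihydroxyacetophenone; 2 prenyl bromide (2.1 equiv)
Product: 3 1-[2,4,6-trihydroxy-3,5-bis(3-methylbut-2-en-1-yl)phenyl]ethan-1-one
Conditions: KOH (2.1 equiv), H2O, 0 °C to rt
Reagents that add atoms: none
Why: In water the phenolate of the acylphloroglucinol 1 reacts with the soft allylic bromide at carbon rather than at its solvated oxygen atoms (phenolate C-alkylation, the classical C-prenylation of acylphloroglucinols), and since ring A has only two free positions, two equivalents of 2 should fill exactly these, rearomatisation by tautomerisation following each alkylation.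

**Step 2**
Reactants: 3 1-[2,4,6-trihydroxy-3,5-bis(3-methylbut-2-en-1-yl)phenyl]ethan-1-one
Product: 4 1-[2-hydroxy-4,6-bis(methoxymethoxy)-3,5-bis(3-methylbut-2-en-1-yl)phenyl]ethan-1-one
Conditions: MOMCl (2.2 equiv), iPr2NEt, CH2Cl2, 0 °C to rt
Reagents that add atoms: chloromethyl methyl ether (MOMCl), COCCl
Why: Williamson-type O-alkylation with the reactive α-chloro ether masks the para hydroxyl and one of the two equivalent ortho hydroxyls, while the last ortho hydroxyl is held back by its hydrogen bond to the acetyl oxygen and stays free as the future O-1 of ring C.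

**Step 3**
Reactants: 5 2-hydroxyterephthalaldehyde; 6 (2-methylprop-1-en-1-yl)boronic acid (1.3 equiv)
Product: 9 2,2-dimethyl-2H-chromene-7-carbaldehyde, via Petasis aminophenol 7 (not isolated), via o-quinone methide 8 (not isolated)
Conditions: Bn2NH (20 mol %), 1,4-dioxane, 90 °C
Reagents that add atoms: none
Why: Bn2NH condenses reversibly with both formyl groups of 5, but only the iminium ion next to the phenol lies within reach of the tetracoordinate aryloxy(alkenyl)boronate that this phenol forms with 6, so the 2-methylprop-1-enyl group migrates from boron to that carbon alone (Petasis borono-Mannich reaction) to give 7, while the remote formyl group is released unchanged. At 90 °C the doubly activated (benzylic and prenyl-type allylic) C–N bond of 7 ionises with loss of the phenol proton, Bn2NH returns to the cycle, and the o-quinone methide 8, a 1-oxatriene O=C–C=CH–CH=CMe2, is set free. Compound 8 closes the six-membered 2H-pyran ring by a thermal disrotatory oxa-6π electrocyclisation that joins the carbonyl oxygen to the CMe2 terminus and is driven by the return of aromaticity to ring B. The closest known reaction type is the amine-catalysed Petasis condensation of salicylaldehydes with alkenylboronic acids to 2H-chromenes. No stereocentre is created in 9, because the new sp3 carbon bears two methyl groups and the racemic centre of 7 is erased in 8, and any E isomer of 8, which cannot reach the oxygen, is recycled by conjugate re-addition of the amine. The step needs site selectivity (pyran carbon para and pyran oxygen meta to the surviving formyl group) and chemoselectivity between two aldehydes, and both are secured by the ortho-hydroxy-formyl pair already present in 5, so that the regioisomer problem of a sigmatropic or electrophilic annulation of a meta-acyl phenol never arises.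

**Step 4**
Reactants: 4 1-[2-hydroxy-4,6-bis(methoxymethoxy)-3,5-bis(3-methylbut-2-en-1-yl)phenyl]ethan-1-one; 9 2,2-dimethyl-2H-chromene-7-carbaldehyde
Product: 10 (E)-3-(2,2-dimethyl-2H-chromen-7-yl)-1-[2-hydroxy-4,6-bis(methoxymethoxy)-3,5-bis(3-methylbut-2-en-1-yl)phenyl]prop-2-en-1-one
Conditions: KOH, EtOH–H2O, rt
Reagents that add atoms: none
Why: Claisen–Schmidt condensation: the acetyl group of 4 is the only enolisable site and 9 cannot enolise, so crossed aldol addition and E1cB loss of water should give the conjugated E-enone, with MOM ethers, prenyl groups and the chromene all inert to hydroxide.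

**Step 5**
Reactants: 10 (E)-3-(2,2-dimethyl-2H-chromen-7-yl)-1-[2-hydroxy-4,6-bis(methoxymethoxy)-3,5-bis(3-methylbut-2-en-1-yl)phenyl]prop-2-en-1-one
Product: 12 2-(2,2-dimethyl-2H-chromen-7-yl)-3-hydroxy-5,7-bis(methoxymethoxy)-6,8-bis(3-methylbut-2-en-1-yl)-4H-chromen-4-one, via trans-dihydroflavonol 11 (not isolated)
Conditions: 30% aq H2O2, NaOH, MeOH, 0 °C to rt
Reagents that add atoms: hydrogen peroxide, OO
Why: Algar–Flynn–Oyamada oxidation: the free phenoxide closes ring C on the enone β-carbon (6-endo oxa-Michael addition), the resulting enolate is hydroxylated by H2O2 to the racemic trans-dihydroflavonol 11, and further alkaline H2O2 dehydrogenates 11 to the flavonol so that both transient stereocentres vanish, while the nucleophilic oxidant leaves the electron-rich prenyl and chromene alkenes untouched.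

**Step 6**
Reactants: 12 2-(2,2-dimethyl-2H-chromen-7-yl)-3-hydroxy-5,7-bis(methoxymethoxy)-6,8-bis(3-methylbut-2-en-1-yl)-4H-chromen-4-one
Product: 13 target
Conditions: conc. HCl (cat.), MeOH, 40 °C
Reagents that add atoms: none
Why: Acid-catalysed transacetalisation to methanol cleaves both aryl MOM acetals through the methoxymethyl oxocarbenium ion at an acidity that should not protonate the prenyl alkenes or the chromene alkene, the latter being deactivated by the electron-poor flavonol ring para to its benzylic carbon.

**Compound list**

1 | 2,4,6-trihydroxyacetophenone | CC(=O)c1c(O)cc(O)cc1O | starting material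
2 | prenyl bromide (1-bromo-3-methylbut-2-ene) | CC(C)=CCBr | starting material
3 | 1-[2,4,6-trihydroxy-3,5-bis(3-methylbut-2-en-1-yl)phenyl]ethan-1-one | CC(=O)c1c(O)c(CC=C(C)C)c(O)c(CC=C(C)C)c1O | intermediate
4 | 1-[2-hydroxy-4,6-bis(methoxymethoxy)-3,5-bis(3-methylbut-2-en-1-yl)phenyl]ethan-1-one | COCOc1c(CC=C(C)C)c(O)c(C(C)=O)c(OCOC)c1CC=C(C)C | intermediate
5 | 2-hydroxyterephthalaldehyde (2-hydroxybenzene-1,4-dicarbaldehyde) | O=Cc1ccc(C=O)c(O)c1 | starting material
6 | (2-methylprop-1-en-1-yl)boronic acid | CC(C)=CB(O)O | starting material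
7 | racemic 4-[1-(dibenzylamino)-3-methylbut-2-en-1-yl]-3-hydroxybenzaldehyde (Petasis aminophenol) | CC(C)=CC(N(Cc1ccccc1)Cc1ccccc1)c1ccc(C=O)cc1O | intermediate
8 | (4Z)-4-(3-methylbut-2-en-1-ylidene)-3-oxocyclohexa-1,5-diene-1-carbaldehyde (o-quinone methide) | O=C1C=C(C=O)C=C/C1=C/C=C(C)C | intermediate
9 | 2,2-dimethyl-2H-chromene-7-carbaldehyde | CC1(C)C=Cc2ccc(C=O)cc2O1 | intermediate
10 | (E)-3-(2,2-dimethyl-2H-chromen-7-yl)-1-[2-hydroxy-4,6-bis(methoxymethoxy)-3,5-bis(3-methylbut-2-en-1-yl)phenyl]prop-2-en-1-one | COCOc1c(CC=C(C)C)c(O)c(C(=O)/C=C/c2ccc3c(c2)OC(C)(C)C=C3)c(OCOC)c1CC=C(C)C | intermediate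
11 | racemic trans-2-(2,2-dimethyl-2H-chromen-7-yl)-3-hydroxy-5,7-bis(methoxymethoxy)-6,8-bis(3-methylbut-2-en-1-yl)chroman-4-one (one enantiomer drawn) | CC(C)=CCc1c(OCOC)c(CC=C(C)C)c2O[C@H](c3ccc4c(c3)OC(C)(C)C=C4)[C@@H](O)C(=O)c2c1OCOC | intermediate
12 | 2-(2,2-dimethyl-2H-chromen-7-yl)-3-hydroxy-5,7-bis(methoxymethoxy)-6,8-bis(3-methylbut-2-en-1-yl)-4H-chromen-4-one | CC(C)=CCc1c(OCOC)c(CC=C(C)C)c2oc(-c3ccc4c(c3)OC(C)(C)C=C4)c(O)c(=O)c2c1OCOC | intermediate
13 | 2-(2,2-dimethyl-2H-chromen-7-yl)-3,5,7-trihydroxy-6,8-bis(3-methylbut-2-en-1-yl)-4H-chromen-4-one | CC(C)=CCc1c(O)c(CC=C(C)C)c2oc(-c3ccc4c(c3)OC(C)(C)C=C4)c(O)c(=O)c2c1O | target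

**Step count**

Total step count: 6. Longest linear sequence: 5 (steps 1, 2, 4, 5, 6).

**Steps most likely to fail**

1. **Step 5.**
   - Risk: the ortho MOM ether and the flanking prenyl group twist the carbonyl group out of the plane of ring A. Epoxidation of the enone may then outrun the oxa-Michael closure, and the phenoxide would open the epoxide at the α-carbon, giving five-membered instead of six-membered ring closure.
   - Fallback: it sets out from 10 and comes back to the route at 13.
     - The phenol of 10 would be capped (MOMCl, NaH, DMF) to give the tris(methoxymethyl) chalcone F1.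
     - Weitz–Scheffer epoxidation (H2O2, NaOH, MeOH–THF) would then give the racemic trans-epoxy ketone F2.
     - HCl in MeOH would remove all three MOM groups. One of the two equivalent freed ortho phenols would then open the protonated epoxide at its benzylic carbon with inversion (6-endo), giving the racemic trans-dihydroflavonol F3.
     - Acyloin oxidation of F3 with Bi(OAc)3 in AcOH at 80 °C (trivalent bismuth leaves alkenes alone), followed by enolisation, gives 13.

2. **Step 3.**
   - Risk: protodeboronation of 6 may be faster than the alkenyl transfer. Expulsion of the amine from the electron-poor ring may be slow, and the catalyst may be tied up at the remote formyl group.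
   - Fallback: it sets out from 5 and comes back to the route at 9.
     - The remote formyl group is the more electrophilic one because it is not hydrogen-bonded. It would be masked selectively (ethylene glycol, 1 equiv, p-TsOH cat., toluene, water separator) to give 4-(1,3-dioxolan-2-yl)-2-hydroxybenzaldehyde F4.
     - Addition of Me2C=CHMgBr (2.2 equiv, THF, 0 °C) would give racemic 5-(1,3-dioxolan-2-yl)-2-(1-hydroxy-3-methylbut-2-en-1-yl)phenol F5.
     - Warming F5 with dilute HCl in THF would dehydrate the benzylic, allylic carbinol to the same type of o-quinone methide, which closes by oxa-6π electrocyclisation. The acetal is hydrolysed in the same operation, giving 9.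

3. **Step 1.**
   - Risk: poor control of the degree and site of alkylation, that is O-alkylation, incomplete alkylation, or geminal dialkylation with dearomatisation.
   - Fallback: it sets out from 1 (with 2) and comes back to the route at 3.
     - O-alkylation under non-aqueous conditions (2, K2CO3, acetone, reflux) would give 1-[2-hydroxy-4,6-bis(3-methylbut-2-en-1-yloxy)phenyl]ethan-1-one F6.
     - An acidic-clay-mediated 1,3-shift of both prenyl groups from oxygen to carbon (montmorillonite K10, CH2Cl2, rt) would follow. It can end only at the two free ring positions and so converges on 3.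

**Further compounds**

F1 | step 5 | (E)-3-(2,2-dimethyl-2H-chromen-7-yl)-1-[2,4,6-tris(methoxymethoxy)-3,5-bis(3-methylbut-2-en-1-yl)phenyl]prop-2-en-1-one | COCOc1c(CC=C(C)C)c(OCOC)c(C(=O)/C=C/c2ccc3c(c2)OC(C)(C)C=C3)c(OCOC)c1CC=C(C)C
F2 | step 5 | racemic trans-[3-(2,2-dimethyl-2H-chromen-7-yl)oxiran-2-yl][2,4,6-tris(methoxymethoxy)-3,5-bis(3-methylbut-2-en-1-yl)phenyl]methanone (one enantiomer drawn) | COCOc1c(CC=C(C)C)c(OCOC)c(C(=O)[C@H]4O[C@@H]4c2ccc3c(c2)OC(C)(C)C=C3)c(OCOC)c1CC=C(C)C
F3 | step 5 | racemic trans-2-(2,2-dimethyl-2H-chromen-7-yl)-3,5,7-trihydroxy-6,8-bis(3-methylbut-2-en-1-yl)chroman-4-one (one enantiomer drawn) | CC(C)=CCc1c(O)c(CC=C(C)C)c2O[C@H](c3ccc4c(c3)OC(C)(C)C=C4)[C@@H](O)C(=O)c2c1O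
F4 | step 3 | 4-(1,3-dioxolan-2-yl)-2-hydroxybenzaldehyde | O=Cc1ccc(C2OCCO2)cc1O
F5 | step 3 | racemic 5-(1,3-dioxolan-2-yl)-2-(1-hydroxy-3-methylbut-2-en-1-yl)phenol | CC(C)=CC(O)c1ccc(C2OCCO2)cc1O
F6 | step 1 | 1-[2-hydroxy-4,6-bis(3-methylbut-2-en-1-yloxy)phenyl]ethan-1-one | CC(=O)c1c(O)cc(OCC=C(C)C)cc1OCC=C(C)C
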